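The numbers in the tables were generated by integration with constants of no real substance; scatter was added.

Compare two oak readings: from 1.04 d to 2.08 d time doubles, while product goes from 4% to 17%, 4.25 times as much.

| setting | oak | maple | beta | delta | eta |
|---|---|---|---|---|---|
| substrate | 0.076 M | 0.076 M | 0.076 M | 0.076 M | 0.076 M |
| reagent | 0.95 equiv | 0.95 equiv | 0.950 equiv | 0.950 equiv | 0.950 equiv |
| catalyst | 0.15 mol% | 0.24 mol% | 0.11 mol% | 0.11 mol% | 0.11 mol% |
| temperature | −12 °C | 15 °C | 0 °C | −25 °C | 25 °C |
| remark | run made earlier | run made earlier |  |  |  |
| time |  |  | 3.0 d | 3.0 d | 3.0 d |

| oak: time / d | oak: product / % | maple: time / h | maple: product / % |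
|---|---|---|---|
| 0.417 | 3 | 2.50 | 7 |
| 1.04 | 4 | 8.00 | 24 |
| 2.08 | 17 | 12.0 | 27 |
| 3.00 | 25 | 20.0 | 35 |
| 5.00 | 40 | 30.0 | 38 |

(each reading ± 1.5 percentage points)

- the earlier runs were read with a standard deviation of 1.5 percentage points
- a reading or a percentage of product counts all its forms, free or not

* the flask that comes out highest in amount of product, in percent of the substrate charged, or "all alike" when all lie within 1.5 percentage points (beta / delta / eta / all alike)
* product at the end, in percent of the substrate charged, beta
* product at the end, in percent of the substrate charged, delta
* product at the end, in percent of the substrate charged, eta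

Read that square in time as a lag phase: take the rate of product to be first-order in [intermediate], which starts empty and grows with time. Define the filling time θ as the time of an early reading divided by the square root of its product fraction, so that early product is (t/θ)². Assume, as my own step, that the catalyst acts in both stages, which makes θ go as one over the loading.

Oak gives 5.04 d and maple's first reading gives 0.394 d. At the new loading these become 6.88 d and 0.859 d, a factor of 8.01 between the two temperatures. Draw ln θ straight in temperature through these two values and extend the line beyond them for delta and eta. This gives 18.7 d as the filling time of delta, longer than its 3.0 d, so I take the square to hold in delta and expect 2.57%.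

Now turn the question round: what must be true for eta to beat beta? Beta has θ of 2.73 d, so t/θ is 1.10, close to the 0.991 of oak's last reading, and I put beta near that reading, 40%. Eta has θ of 0.398 d, and its lag ends well inside the run. It would therefore need a ceiling above 40%, while maple, colder, reads 38% at its end. Maple also reads 24% at t/θ of 0.847, while oak read 25% at 0.595, so on this scale the maple readings lie lower than the oak readings. I put eta below 38% and choose beta.

The forecast also chose beta but differs from me on beta and delta, giving 27%, 7% and 12% for beta, delta and eta, with the ground “Yield ceiling therefore falls with warming”.

The flasks give 39.6% for beta, 3.14% for delta and 20.2% for eta, so beta is highest.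

    substrate + catalyst → catalyst + intermediate (k = 79.3 M⁻¹ min⁻¹, Ea = 57.0 kJ mol⁻¹)
    reagent + catalyst + intermediate ⇌ catalyst + product (K = 3.77 M⁻¹, k = 304 M⁻² min⁻¹, Ea = 41.0 kJ mol⁻¹, ΔH = −31.0 kJ mol⁻¹)
    crystals ⇌ product, rate k3*(cs3 - [product]) while solid is left; crystals form when [product] > cs3 (solubility = 13.0 mM, k = 0.283 min⁻¹)
    (constants at 25 °C)

In delta the half-life of substrate by the first step at the end, 7.5 d, is longer than the run, and at the end intermediate is made 3.81 times faster than it is used up, each step taken net, with 75.7% substrate and 21.2% intermediate beside the product. Delta's filling time of 18.7 d gives 2.57% at the end of delta against 3.14%; for the neighbour flask, delta left until 12.0 d, it gives 41.2%, more than the 25.0% of product that flask holds, with 42.1% intermediate.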